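## The problem

Atoms are numbered in the order of the target SMILES (C1–C4, Br5, C6, C7, O8, C9–C11, O12, C13–C17, Br18, C19–C22, O23, C24, O25, C26). Ring C is the cyclopentane C2/C4/C6/C7/C9, ring A the cyclohexane C11/C13/C14/C15/C24/C26, and ring B the bromocyclohexane C15/C17/C19/C20/C21/C24.

Neoirietetraol 35 joins a trans-decalin (rings A and B) through its tertiary carbinol C11 to the quaternary C9 of ring C. C9 is itself flanked by the gem-dimethyl carbon C2, so the C9–C11 bond links two fully substituted carbons and cannot reasonably be made late.

There are eight stereocentres. On ring C, Br5, O8 and C11 all sit on one face (C4, C7, C9). On the decalin (C11, C15, C17, C21, C24) the C15 methyl and O25 are trans-diaxial at the ring fusion, O23 and O25 are trans-diaxial, O12 and O25 are syn-diaxial, and Br18 is equatorial and cis to the C15 methyl.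

The two halves are separated by the C9–C11 bond and cannot control each other, so each has to be made in absolute configuration. Within each half relay is possible: C4 can direct C7 and C9, and the angular C15 methyl can direct C24, C21 and C11 once the bicycle is rigid.

Both bromides are secondary and neopentylic. In the finished trans-decalin a substitution at C17 would have to enter eclipsed with the axial C15 methyl, and a late double substitution in a polyol is not credible. The bromides therefore have to enter on small intermediates and survive what follows, which excludes hot strong base, hydrogenolysis and HMPA-activated SmI2.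

The three tertiary alcohols dehydrate or rearrange in strong acid. Any β-hydroxy carbonyl compound with C9 as its α-carbon can open ring C by retro-aldol cleavage unless O8 is capped.

The enabling feature is that O8 on C7 and carbon C11 on C9 are cis on ring C. A four-membered lactone O8–C11 can bridge them, so ring C, the quaternary C9 and the C7 carbinol can be made together from an open-chain aldehyde acid, with C11 left as an acylating carbon for the junction to the decalin.

## Retrosynthesis

**35 back to 32 (C21–O23 and the epoxide).** The trans-diaxial C21/C24 diol is the signature of an epoxide opened by water, so 35 is traced through its O8 silyl ether 34 to the C21–C24 epoxide 33, and 33 to the octalinol 32. Dihydroxylation would give the cis diol, and a C21 ketone plus a methyl nucleophile would cost extra redox steps. The precursor 32 has two stereocentres fewer. The forward steps ask for epoxidation anti to the axial C15 methyl (also the face of O12) and for diaxial opening at C21 in acid mild enough for three tertiary alcohols.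

**32 back to 31 (C11–C13, ring A).** Cutting C11–C13 turns the tertiary carbinol into the ketone 31 and a primary iodide, an intramolecular Barbier closure. The neighbouring cut, C11–C26, is better made intermolecularly one step earlier, and a closure onto this very hindered ketone is most reliable when it is a six-membered ring formed by a primary organometallic. The forward reaction must place the bulky ring C substituent equatorial, giving O12 axial and anti to the C15 methyl, and must spare two secondary bromides.

**31 back to 19 and 29 (C11–C26, the union).** The β,γ-unsaturated ketone 31 comes by oxidation from the alcohol 30, and 30 from an ene reaction between the ring C aldehyde 19 and the exocyclic methylene compound 29. An allylmetal built on C26 would react through C21, and an enolate alkenylation needs hot strong base that the halides would not survive. The ene reaction bonds at the CH2 terminus and moves the double bond to C21=C24, exactly where the epoxide is wanted. The cut divides the molecule into two fragments of similar size.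

**19 back to 14 (C11 oxidation level and Br5).** The aldehyde 19 is the β-lactone at a lower oxidation level: Weinreb aminolysis of the bromo lactone 16 gives 17, O8 is silylated (18) and the amide is reduced. Br5 is introduced on the hydroxy lactone 15 by substitution with inversion (16). At that stage the cis substituents on C7 and C9 are tied back in the small lactone ring, so the concave face of C4 is as open as it will ever be; later C9 carries the whole decalin. 15 comes from the silyl ether 14.

**14 back to 12 (C7–C9 and O8–C11, the key step).** The bicyclic β-lactone 14 is opened at both bonds to the aldehyde acid 12. No neighbouring cut forms ring C, the quaternary C9 and the C7 carbinol at once, and this one also funnels both C9 epimers of 12 through one planar enolate. The precursor is acyclic with a single defined stereocentre (C4). The forward reaction must favour intramolecular aldol addition over reactions of the enolisable aldehyde and must place the lactone anti to the C4 silyloxy group.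

**12 back to 1 and 2 (the chain).** C11 and C7 are distinguished by origin: the acid comes from a vinyl group (9 to 11 via 10) and the aldehyde from an ester (11 to 12). Allylation of a 4-oxo ester, the obvious alternative, was rejected because the 4-hydroxy ester lactonises onto C11 (five-membered ring, gem-dimethyl assisted). Saponifying a hindered ester beside a β-silyloxy aldehyde would also invite elimination. C4 is set by asymmetric hydrogenation of the β-keto ester 7 (to 8, silylated to 9). 7 comes by one-carbon-pair homologation of aldehyde 5, and 5 by a Claisen rearrangement (via 3 and 4) that forms the hindered C2–C9 bond from isobutyraldehyde 1 and crotyl alcohol 2.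

**29 back to 20 and 21 (ring B).** The methylene carbon C26 of 29 comes from the ketone 28. The iodoethyl chain comes from an allyl group by ozonolysis, reduction (27, via 26) and iodination. The C21 methyl comes by enolate methylation of 24 (to 25), possible only on that side. Br18 comes from the ketol 23 by substitution with inversion on the mobile monocycle. 23 comes by desymmetrising reduction of the dione 22, which sets C15 and C17 together, and 22 by C-allylation of 2-methylcyclohexane-1,3-dione 20 with allyl bromide 21.

## Roads not taken

**Alternative 1:** The cut is C11–C13 of ring A in a fully oxygenated precursor. The iodo hydroxy ketone A1 (C11 ketone, free C24 carbinol, iodide on C13) is treated with SmI2 and HMPA. The alkylsamarium adds to the ketone held in a chelate with the C24 alkoxide and gives the protected tetraol A2 with O12 and O25 syn-diaxial.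
- Merits: the chelate controls C11 more firmly than the conformational argument used in step 22 of the chosen plan, and that is conceded. Closing ring A last is also highly convergent.
- Weak points: it is a plan for ring A only and says nothing about ring C or C9. The diol of A1 has to be set on a flexible monocyclic ring B, where nothing rigid decides the face. A2 carries C4 and C17 as inverted benzyl ethers, so both bromides would come from substitution after the decalin is rigid, and HMPA forbids installing them earlier.
- Comparison: the chosen plan uses the same bond for ring A but closes it before the diol exists. It accepts weaker control at C11 and sets against it the rigid-octalin control of C21/C24 and bromides installed where substitution is feasible. The chelated variant is kept as the fallback to step 22.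

**Alternative 2:** The cut removes the C9 methyl (C9–C10) and one C2 methyl (C2–C3) from a cyclopentenone. Me2CuLi with Me3SiCl adds to the β-carbon C9 of the enone A3 anti to the C7 silyloxy group, and the C2 enolate is methylated with iodomethane to give the cyclopentanone A4.
- Merits: it is short, uses classical cuprate chemistry, makes both quaternary carbons in one flask, and the C4 ketone allows either carbinol epimer. It reaches ring C in fewer steps than the seven of the chosen plan, and that is conceded.
- Weak points: a β,β-disubstituted α-methyl enone is a poor cuprate acceptor. Methylating a hindered tetrasubstituted enolate beside a new quaternary carbon competes with O-alkylation and with enolate equilibration toward C6, from where O8 is lost by β-elimination. C11 emerges as a protected CH2OH that must be unmasked and oxidised before it can acylate. The absolute configuration has to come from a separately made enantiopure A3.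
- Comparison: the chosen plan is longer to ring C but sets the absolute configuration by catalysis, locks C7 against C9 through the lactone ring, keeps C11 at the acid level, and brominates C4 on the compact lactone.

**Alternative 3:** The cut is C2–C9 with ring contraction. BF3·OEt2 opens the trimethylcyclohexene oxide A5 at tertiary C9, and ring carbon C2 migrates from C11 to C9, giving the ring C carbaldehyde A6.
- Merits: a stereospecific 1,2-shift makes the vicinal quaternary pair without any intermolecular bond formation at a hindered centre. It also delivers C11 directly as the aldehyde, which the chosen plan reaches only three operations after its lactone; that is conceded.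
- Weak points: the cation at C9 is destabilised by the adjacent C7 silyloxy group, and hydride shift from C11 (giving a cyclohexanone) competes with migration of C2. The Lewis acid threatens the silyl ether. A5, a fully substituted stereodefined epoxide, would itself need a long sequence with the epoxide face to be controlled. A6 again carries C4 as a benzyl ether, postponing bromination.
- Comparison: the chosen plan pays more steps after ring closure but has a predictable selectivity model, a convergent funnel for C9, and an early bromination.

Key step: step 7

Assumption: HBTM (homobenzotetramisole) is used as the isothiourea enantiomer matched to the (4S) centre of 12, to be assigned in trial runs.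

## Route

Step 1
Reactants: 1 isobutyraldehyde; 2 (E)-but-2-en-1-ol
Product: 5 2,2,3-trimethylpent-4-enal (racemic), via dicrotyl acetal 3 (not isolated), via crotyl isobutenyl ether 4 (not isolated)
Conditions: p-TsOH·H2O (cat.), p-cymene, 110 → 150 °C, Dean–Stark
Reagents that add atoms: none
Why: Acid-catalysed acetalisation and loss of crotyl alcohol give the allyl vinyl ether 4, whose Claisen rearrangement joins the future C2 and C9 and leaves an aldehyde (future C4) and a vinyl group (future C11). The new centre C9 is racemic, which is harmless because it is made planar in the key step.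

Step 2
Reactants: 5 2,2,3-trimethylpent-4-enal; 6 ethyl diazoacetate
Product: 7 ethyl 4,4,5-trimethyl-3-oxohept-6-enoate (racemic)
Conditions: SnCl2 (10 mol%), CH2Cl2, rt
Reagents that add atoms: none
Why: Roskamp homologation: the SnCl2-activated aldehyde is attacked by the diazo carbon and a 1,2-hydride shift with loss of N2 gives the β-keto ester, adding C6 and C7. An α-quaternary aldehyde cannot enolise or self-condense, which suits this reaction.

Step 3
Reactants: 7 ethyl 4,4,5-trimethyl-3-oxohept-6-enoate
Product: 8 ethyl (3S)-3-hydroxy-4,4,5-trimethylhept-6-enoate (both C5 epimers)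
Conditions: RuCl2[(R)-BINAP] (1 mol%), H2 (4 atm), EtOH, 50 °C
Reagents that add atoms: none
Why: Noyori hydrogenation of a β-keto ester through its Ru chelate; the (R)-BINAP complex should give the (3S) carbinol (the usual sense for β-keto esters, the descriptor being S because the tertiary alkyl group outranks CH2CO2Et), and this carbon becomes C4. Catalyst control should override the remote racemic centre, and the chloride-bearing Ru–BINAP complex is not expected to reduce an isolated, hindered vinyl group at low pressure.

Step 4
Reactants: 8 ethyl (3S)-3-hydroxy-4,4,5-trimethylhept-6-enoate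
Product: 9 ethyl (3S)-3-[(tert-butyldimethylsilyl)oxy]-4,4,5-trimethylhept-6-enoate
Conditions: TBSOTf, 2,6-lutidine, CH2Cl2, 0 °C
Reagents that add atoms: tert-butyldimethylsilyl triflate, CC(C)(C)[Si](C)(C)OS(=O)(=O)C(F)(F)F
Why: A silyl triflate with a hindered pyridine base silylates the neopentylic secondary alcohol without the alkoxide conditions that would provoke retro-aldol cleavage of a β-hydroxy ester. The silyl ether also blocks lactonisation onto C11 in all later steps.

Step 5
Reactants: 9 ethyl (3S)-3-[(tert-butyldimethylsilyl)oxy]-4,4,5-trimethylhept-6-enoate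
Product: 11 (4S)-4-[(tert-butyldimethylsilyl)oxy]-6-ethoxy-2,3,3-trimethyl-6-oxohexanoic acid, via aldehyde ester 10 (not isolated)
Conditions: O3, CH2Cl2, −78 °C; Me2S; then NaClO2, NaH2PO4, 2-methylbut-2-ene, t-BuOH/H2O, 0 °C → rt
Reagents that add atoms: ozone, [O-][O+]=O; sodium chlorite, [Na+].[O-]Cl=O
Why: Ozonolysis cleaves the only alkene to the C11 aldehyde 10 and Pinnick oxidation takes it to the acid without touching the ester or the silyl ether. Epimerisation at C9 in 10 is of no consequence.

Step 6
Reactants: 11 (4S)-4-[(tert-butyldimethylsilyl)oxy]-6-ethoxy-2,3,3-trimethyl-6-oxohexanoic acid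
Product: 12 (4S)-4-[(tert-butyldimethylsilyl)oxy]-2,3,3-trimethyl-6-oxohexanoic acid (2R epimer drawn; 2S epimer also present)
Conditions: i-Bu2AlH (2.2 equiv), CH2Cl2, −78 °C; aq. potassium sodium tartrate, then pH 4
Reagents that add atoms: none
Why: The first equivalent of i-Bu2AlH turns the acid into an aluminium carboxylate that is inert at −78 °C, and the second reduces the ethyl ester to a stable tetrahedral intermediate that gives the aldehyde on work-up (partial reduction of an ester). The C7 aldehyde and the C11 acid are thus distinguished by their origin.

Step 7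
Reactants: 12 (4S)-4-[(tert-butyldimethylsilyl)oxy]-2,3,3-trimethyl-6-oxohexanoic acid
Product: 14 (1R,3S,5S)-3-[(tert-butyldimethylsilyl)oxy]-1,2,2-trimethyl-6-oxabicyclo[3.2.0]heptan-7-one, via tosyl mixed anhydride 13 (not isolated)
Conditions: TsCl (1.3 equiv), i-Pr2NEt (4 equiv), LiCl (1 equiv), the matched HBTM enantiomer (20 mol%), CH2Cl2, rt, slow addition of 12 at high dilution
Reagents that add atoms: none
Why: TsCl and i-Pr2NEt convert the acid into the mixed anhydride 13, the isothiourea is acylated, and deprotonation gives a planar C9 ammonium enolate, so both C9 epimers enter one intermediate. The enolate carbon adds to the C7 aldehyde in a 5-exo-trig closure with the enolate double bond outside the new ring (ring C), and the resulting alkoxide O8 attacks the acylammonium carbon C11 in a 4-exo-trig acyl substitution that closes the β-lactone and releases the catalyst. The closest known reaction type is the nucleophile-catalysed aldol-lactonisation of aldehyde acids and keto acids to cyclopentane-fused β-lactones, which includes α-branched acids that give a quaternary α-carbon. C7 is fixed against C9 by the four-membered ring, since only the aldolate with O8 cis to C11 can lactonise and the other can revert. The face of this pair relative to C4 is set by the substrate, which should place the silyloxy group on the convex face away from the forming lactone, and by the catalyst, whose phenyl group shields one face of the enolate. The step needs intramolecular aldol addition to win over intermolecular reactions of the enolisable aldehyde; the gem-dimethyl group at C2 (Thorpe–Ingold effect), slow addition at high dilution and LiCl as a mild activator of the aldehyde should secure this. The quaternary C9 of the product cannot epimerise.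

Step 8
Reactants: 14 (1R,3S,5S)-3-[(tert-butyldimethylsilyl)oxy]-1,2,2-trimethyl-6-oxabicyclo[3.2.0]heptan-7-one
Product: 15 (1R,3S,5S)-3-hydroxy-1,2,2-trimethyl-6-oxabicyclo[3.2.0]heptan-7-one
Conditions: HF (48% aq.), MeCN, rt
Reagents that add atoms: none
Why: Aqueous HF in acetonitrile cleaves the hindered silyl ether under acidic conditions that leave the β-lactone intact, whereas basic fluoride would open it. The C4 hydroxyl is trans to the lactone and cannot translactonise.

Step 9
Reactants: 15 (1R,3S,5S)-3-hydroxy-1,2,2-trimethyl-6-oxabicyclo[3.2.0]heptan-7-one
Product: 16 (1R,3R,5S)-3-bromo-1,2,2-trimethyl-6-oxabicyclo[3.2.0]heptan-7-one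
Conditions: CBr4, PPh3, toluene, 60 °C
Reagents that add atoms: carbon tetrabromide, BrC(Br)(Br)Br
Why: Appel reaction: the alkoxyphosphonium ion is displaced by bromide with inversion, which puts Br5 on the face of O8 and C11. The substitution is neopentylic and is placed here because the cis substituents on C7 and C9 are tied back in the small lactone ring, leaving the concave face of C4 as accessible as it can be; the conditions are neutral toward the β-lactone.

Step 10
Reactants: 16 (1R,3R,5S)-3-bromo-1,2,2-trimethyl-6-oxabicyclo[3.2.0]heptan-7-one
Product: 17 (1R,2S,4R)-4-bromo-2-hydroxy-N-methoxy-N,1,5,5-tetramethylcyclopentane-1-carboxamide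
Conditions: MeNH(OMe)·HCl, AlMe3, CH2Cl2, 0 °C → rt
Reagents that add atoms: N,O-dimethylhydroxylamine hydrochloride, CNOC.Cl
Why: Weinreb aminolysis: the aluminium amide attacks the strained acyl carbon C11 and cleaves the C11–O8 bond, using the lactone as the acylating agent it was built to be. No stereocentre is touched.

Step 11
Reactants: 17 (1R,2S,4R)-4-bromo-2-hydroxy-N-methoxy-N,1,5,5-tetramethylcyclopentane-1-carboxamide
Product: 18 (1R,2S,4R)-4-bromo-N-methoxy-N,1,5,5-tetramethyl-2-[(triethylsilyl)oxy]cyclopentane-1-carboxamide
Conditions: TESOTf, 2,6-lutidine, CH2Cl2, −78 → 0 °C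
Reagents that add atoms: triethylsilyl triflate, CC[Si](CC)(CC)OS(=O)(=O)C(F)(F)F
Why: Silylation of O8 prevents retro-aldol opening of ring C in the later β-oxygenated carbonyl compounds and protects the carbinol from the oxidant of step 21. A silyl triflate is needed for this hindered alcohol.

Step 12
Reactants: 18 (1R,2S,4R)-4-bromo-N-methoxy-N,1,5,5-tetramethyl-2-[(triethylsilyl)oxy]cyclopentane-1-carboxamide
Product: 19 (1R,2S,4R)-4-bromo-1,5,5-trimethyl-2-[(triethylsilyl)oxy]cyclopentane-1-carbaldehyde
Conditions: i-Bu2AlH, THF, −78 °C; aq. potassium sodium tartrate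
Reagents that add atoms: none
Why: Hydride reduction of the Weinreb amide stops at the chelated tetrahedral intermediate and gives the aldehyde on work-up. The aldehyde has no α-hydrogen, so it can neither epimerise nor eliminate, and the secondary bromide is inert to i-Bu2AlH at −78 °C.

Step 13
Reactants: 20 2-methylcyclohexane-1,3-dione; 21 allyl bromide
Product: 22 2-methyl-2-(prop-2-en-1-yl)cyclohexane-1,3-dione
Conditions: NaOH (1 M aq.), rt
Reagents that add atoms: none
Why: C-Allylation of the stabilised enolate of a cyclic 1,3-dione with an activated halide in aqueous base. It creates the prochiral quaternary carbon C15 with a three-carbon handle for the C14–C13 chain.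

Step 14
Reactants: 22 2-methyl-2-(prop-2-en-1-yl)cyclohexane-1,3-dione
Product: 23 (2R,3R)-3-hydroxy-2-methyl-2-(prop-2-en-1-yl)cyclohexan-1-one
Conditions: (S)-2-methyl-CBS-oxazaborolidine (20 mol%), catecholborane, toluene, −78 °C
Reagents that add atoms: none
Why: CBS reduction desymmetrises the dione: with the quaternary carbon as the large group the (S)-oxazaborolidine should give the (R) carbinol, and hydride enters the carbonyl whose reacting face is anti to the allyl group, so the hydroxyl ends up cis to the allyl group and C15 is fixed with it. This sets C15 and, after inversion in step 15, C17.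

Step 15
Reactants: 23 (2R,3R)-3-hydroxy-2-methyl-2-(prop-2-en-1-yl)cyclohexan-1-one
Product: 24 (2S,3S)-3-bromo-2-methyl-2-(prop-2-en-1-yl)cyclohexan-1-one
Conditions: CBr4, PPh3, CH2Cl2, 0 °C → reflux
Reagents that add atoms: carbon tetrabromide, BrC(Br)(Br)Br
Why: Appel reaction with inversion gives the bromide cis to the C15 methyl group. The substitution is neopentylic but is done on the conformationally mobile monocycle, where the neighbouring carbonyl disfavours ionisation and hence Wagner–Meerwein shifts.

Step 16
Reactants: 24 (2S,3S)-3-bromo-2-methyl-2-(prop-2-en-1-yl)cyclohexan-1-one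
Product: 25 (2S,3S)-3-bromo-2,6-dimethyl-2-(prop-2-en-1-yl)cyclohexan-1-one (both C6 epimers)
Conditions: LiN(i-Pr)2, THF, −78 °C; MeI, −78 → −20 °C
Reagents that add atoms: iodomethane, CI
Why: Kinetic enolate formation is possible only toward C21 because C15 is quaternary, and methylation installs the C21 methyl group. The C21 configuration is irrelevant since this carbon becomes trigonal in step 20, and enolate formation at −78 °C should outrun elimination of the bromide.

Step 17
Reactants: 25 (2S,3S)-3-bromo-2,6-dimethyl-2-(prop-2-en-1-yl)cyclohexan-1-one
Product: 27 (2S,3S)-3-bromo-2-(2-hydroxyethyl)-2,6-dimethylcyclohexan-1-one, via keto aldehyde 26 (not isolated)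
Conditions: O3, CH2Cl2/MeOH, −78 °C; then NaBH4, −78 → −40 °C
Reagents that add atoms: ozone, [O-][O+]=O
Why: Ozonolysis removes the terminal carbon of the allyl group and NaBH4 at low temperature reduces the aldehyde 26 and the peroxidic intermediates, while the ketone, flanked by a quaternary and a tertiary carbon, is left alone. This leaves the two-carbon C14–C13 chain.

Step 18
Reactants: 27 (2S,3S)-3-bromo-2-(2-hydroxyethyl)-2,6-dimethylcyclohexan-1-one
Product: 28 (2S,3S)-3-bromo-2-(2-iodoethyl)-2,6-dimethylcyclohexan-1-one
Conditions: I2, PPh3, imidazole, CH2Cl2, 0 °C → rt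
Reagents that add atoms: iodine, II
Why: Appel-type iodination of the primary alcohol, which reacts through its open hydroxy ketone form, gives the iodide needed for ring closure. The secondary bromide and the hindered ketone are unaffected.

Step 19
Reactants: 28 (2S,3S)-3-bromo-2-(2-iodoethyl)-2,6-dimethylcyclohexan-1-one
Product: 29 (1S,2S)-1-bromo-2-(2-iodoethyl)-2,4-dimethyl-3-methylidenecyclohexane (both C4 epimers)
Conditions: Cp2Ti(μ-Cl)(μ-CH2)AlMe2 (Tebbe reagent), pyridine, THF/toluene, −40 °C → rt
Reagents that add atoms: Tebbe reagent, C[Al-]1(C)C[Ti]([Cl+]1)(C2C=CC=C2)C2C=CC=C2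
Why: Tebbe methylenation converts the hindered, enolisable ketone into the exocyclic alkene that carries C26. The reagent is non-basic and tolerates alkyl halides.

Step 20
Reactants: 19 (1R,2S,4R)-4-bromo-1,5,5-trimethyl-2-[(triethylsilyl)oxy]cyclopentane-1-carbaldehyde; 29 (1S,2S)-1-bromo-2-(2-iodoethyl)-2,4-dimethyl-3-methylidenecyclohexane
Product: 30 1-[4-bromo-1,5,5-trimethyl-2-(triethylsilyloxy)cyclopentyl]-2-[(5S,6S)-5-bromo-6-(2-iodoethyl)-2,6-dimethylcyclohex-1-en-1-yl]ethan-1-ol (ring C configured as in 19; both carbinol epimers)
Conditions: Me2AlCl (2 equiv), CH2Cl2, −78 → 0 °C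
Reagents that add atoms: none
Why: Carbonyl–ene reaction promoted by Me2AlCl: the aldehyde carbon C11 bonds to the CH2 terminus (C26) of the 1,1-disubstituted alkene and the only allylic hydrogen, on C21, is transferred to oxygen, so the double bond moves to C21=C24. The reagent scavenges protons, and the new carbinol centre is removed in step 21.

Step 21
Reactants: 30 ene adduct (both carbinol epimers)
Product: 31 1-[(1R,2S,4R)-4-bromo-1,5,5-trimethyl-2-(triethylsilyloxy)cyclopentyl]-2-[(5S,6S)-5-bromo-6-(2-iodoethyl)-2,6-dimethylcyclohex-1-en-1-yl]ethan-1-one
Conditions: Dess–Martin periodinane, NaHCO3, CH2Cl2, 0 °C → rt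
Reagents that add atoms: none
Why: Dess–Martin oxidation of the hindered secondary alcohol under buffered conditions gives the ketone needed for ring closure. The tetrasubstituted β,γ-double bond has no reason to move into conjugation.

Step 22
Reactants: 31 iodo ketone
Product: 32 octalinol with rings A–C closed (4R,7S,9R,11R,15S,17S in target numbering; O12 free; O8 as triethylsilyl ether; C21=C24 double bond)
Conditions: SmI2 (2.5 equiv), Fe(dbm)3 (2 mol%), THF, −78 °C → rt
Reagents that add atoms: none
Why: Barbier cyclisation: SmI2 reduces the primary iodide and the alkylsamarium adds to the ketone through a six-membered chair transition state with the bulky ring C substituent equatorial and the C15 methyl axial, which places O12 axial and anti to the C15 methyl group. Without HMPA the two secondary bromides should not be reduced.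

Step 23
Reactants: 32 octalinol
Product: 33 21,24-epoxide of 32 with the oxygen anti to the C15 methyl group (4R,7S,9R,11R,15S,17S,21S,24R)
Conditions: mCPBA, NaHCO3, CH2Cl2, 0 °C
Reagents that add atoms: 3-chloroperbenzoic acid, OOC(=O)c1cccc(Cl)c1
Why: Prilezhaev epoxidation of the electron-rich tetrasubstituted alkene from the face anti to the axial C15 methyl group, which is also the face of the homoallylic hydroxyl O12 that can hydrogen-bond to the peracid. This sets O25 at C24.

Step 24
Reactants: 33 epoxide
Product: 35 neoirietetraol (4R,7S,9R,11R,15S,17S,21R,24R), via C7 triethylsilyl ether 34 (not isolated)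
Conditions: HClO4 (dilute aq.), THF, 0 °C → rt
Reagents that add atoms: water, O
Why: Acid-catalysed epoxide opening follows the Fürst–Plattner rule: water attacks the tertiary C21 from the face of the C15 methyl group and gives the trans-diaxial C21/C24 diol with retention at C24. The same acid hydrolyses the triethylsilyl ether; the secondary bromides and tertiary alcohols should tolerate dilute HClO4 at or below room temperature.

## Compound list

1 | isobutyraldehyde (2-methylpropanal) | CC(C)C=O | starting material
2 | (E)-but-2-en-1-ol (crotyl alcohol) | C/C=C/CO | starting material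
3 | 2-methylpropanal di[(E)-but-2-enyl] acetal | CC(C)C(OC/C=C/C)OC/C=C/C | intermediate
4 | (E)-but-2-enyl 2-methylprop-1-enyl ether | CC(C)=COC/C=C/C | intermediate
5 | 2,2,3-trimethylpent-4-enal (racemic) | C=CC(C)C(C)(C)C=O | intermediate
6 | ethyl diazoacetate | CCOC(=O)C=[N+]=[N-] | starting material
7 | ethyl 4,4,5-trimethyl-3-oxohept-6-enoate (racemic) | CCOC(=O)CC(=O)C(C)(C)C(C)C=C | intermediate
8 | ethyl (3S)-3-hydroxy-4,4,5-trimethylhept-6-enoate (both C5 epimers) | CCOC(=O)C[C@H](O)C(C)(C)C(C)C=C | intermediate
9 | ethyl (3S)-3-[(tert-butyldimethylsilyl)oxy]-4,4,5-trimethylhept-6-enoate (both C5 epimers) | CCOC(=O)C[C@H](O[Si](C)(C)C(C)(C)C)C(C)(C)C(C)C=C | intermediate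
10 | ethyl (3S)-3-[(tert-butyldimethylsilyl)oxy]-4,4,5-trimethyl-6-oxohexanoate (both C5 epimers) | CCOC(=O)C[C@H](O[Si](C)(C)C(C)(C)C)C(C)(C)C(C)C=O | intermediate
11 | (4S)-4-[(tert-butyldimethylsilyl)oxy]-6-ethoxy-2,3,3-trimethyl-6-oxohexanoic acid (both C2 epimers) | CCOC(=O)C[C@H](O[Si](C)(C)C(C)(C)C)C(C)(C)C(C)C(O)=O | intermediate
12 | (4S)-4-[(tert-butyldimethylsilyl)oxy]-2,3,3-trimethyl-6-oxohexanoic acid (2R epimer drawn; 2S epimer also present; both converge) | CC(C)([C@@H](O[Si](C)(C)C(C)(C)C)CC=O)[C@@H](C)C(O)=O | intermediate
13 | mixed anhydride of 12 with p-toluenesulfonic acid (both C2 epimers) | CC(C)([C@@H](O[Si](C)(C)C(C)(C)C)CC=O)C(C)C(=O)OS(=O)(=O)c1ccc(C)cc1 | intermediate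
14 | (1R,3S,5S)-3-[(tert-butyldimethylsilyl)oxy]-1,2,2-trimethyl-6-oxabicyclo[3.2.0]heptan-7-one (silyloxy group trans to the lactone) | CC1(C)[C@@H](O[Si](C)(C)C(C)(C)C)C[C@@H]2OC(=O)[C@]12C | intermediate
15 | (1R,3S,5S)-3-hydroxy-1,2,2-trimethyl-6-oxabicyclo[3.2.0]heptan-7-one | CC1(C)[C@@H](O)C[C@@H]2OC(=O)[C@]12C | intermediate
16 | (1R,3R,5S)-3-bromo-1,2,2-trimethyl-6-oxabicyclo[3.2.0]heptan-7-one (bromine cis to the lactone) | CC1(C)[C@H](Br)C[C@@H]2OC(=O)[C@]12C | intermediate
17 | (1R,2S,4R)-4-bromo-2-hydroxy-N-methoxy-N,1,5,5-tetramethylcyclopentane-1-carboxamide | CC1(C)[C@H](Br)C[C@H](O)[C@]1(C)C(=O)N(C)OC | intermediate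
18 | (1R,2S,4R)-4-bromo-N-methoxy-N,1,5,5-tetramethyl-2-[(triethylsilyl)oxy]cyclopentane-1-carboxamide | CC1(C)[C@H](Br)C[C@H](O[Si](CC)(CC)CC)[C@]1(C)C(=O)N(C)OC | intermediate
19 | (1R,2S,4R)-4-bromo-1,5,5-trimethyl-2-[(triethylsilyl)oxy]cyclopentane-1-carbaldehyde (Br, silyloxy and formyl groups on one face) | CC1(C)[C@H](Br)C[C@H](O[Si](CC)(CC)CC)[C@]1(C)C=O | intermediate
20 | 2-methylcyclohexane-1,3-dione | CC1C(=O)CCCC1=O | starting material
21 | allyl bromide (3-bromoprop-1-ene) | C=CCBr | starting material
22 | 2-methyl-2-(prop-2-en-1-yl)cyclohexane-1,3-dione | C=CCC1(C)C(=O)CCCC1=O | intermediate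
23 | (2R,3R)-3-hydroxy-2-methyl-2-(prop-2-en-1-yl)cyclohexan-1-one (hydroxyl cis to allyl) | O=C1CCC[C@@H](O)[C@@]1(C)CC=C | intermediate
24 | (2S,3S)-3-bromo-2-methyl-2-(prop-2-en-1-yl)cyclohexan-1-one (bromine cis to methyl) | O=C1CCC[C@H](Br)[C@@]1(C)CC=C | intermediate
25 | (2S,3S)-3-bromo-2,6-dimethyl-2-(prop-2-en-1-yl)cyclohexan-1-one (both C6 epimers) | O=C1C(C)CC[C@H](Br)[C@@]1(C)CC=C | intermediate
26 | 2-[(1S,2S)-2-bromo-1,5-dimethyl-6-oxocyclohexyl]acetaldehyde (both C5 epimers) | O=C1C(C)CC[C@H](Br)[C@@]1(C)CC=O | intermediate
27 | (2S,3S)-3-bromo-2-(2-hydroxyethyl)-2,6-dimethylcyclohexan-1-one (both C6 epimers; may exist partly as the cyclic hemiketal) | O=C1C(C)CC[C@H](Br)[C@@]1(C)CCO | intermediate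
28 | (2S,3S)-3-bromo-2-(2-iodoethyl)-2,6-dimethylcyclohexan-1-one (both C6 epimers) | O=C1C(C)CC[C@H](Br)[C@@]1(C)CCI | intermediate
29 | (1S,2S)-1-bromo-2-(2-iodoethyl)-2,4-dimethyl-3-methylidenecyclohexane (both C4 epimers) | C=C1C(C)CC[C@H](Br)[C@@]1(C)CCI | intermediate
30 | 1-[4-bromo-1,5,5-trimethyl-2-(triethylsilyloxy)cyclopentyl]-2-[(5S,6S)-5-bromo-6-(2-iodoethyl)-2,6-dimethylcyclohex-1-en-1-yl]ethan-1-ol (ring C as in 19; both carbinol epimers) | CC1(C)[C@H](Br)C[C@H](O[Si](CC)(CC)CC)[C@]1(C)C(O)CC1=C(C)CC[C@H](Br)[C@@]1(C)CCI | intermediate
31 | 1-[(1R,2S,4R)-4-bromo-1,5,5-trimethyl-2-(triethylsilyloxy)cyclopentyl]-2-[(5S,6S)-5-bromo-6-(2-iodoethyl)-2,6-dimethylcyclohex-1-en-1-yl]ethan-1-one | CC1(C)[C@H](Br)C[C@H](O[Si](CC)(CC)CC)[C@]1(C)C(=O)CC1=C(C)CC[C@H](Br)[C@@]1(C)CCI | intermediate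
32 | octalinol: target skeleton with C21=C24 double bond, O12 free and axial, O8 as triethylsilyl ether (4R,7S,9R,11R,15S,17S in target numbering) | CC1(C)[C@H](Br)C[C@H](O[Si](CC)(CC)CC)[C@]1(C)[C@@]1(O)CC[C@]2(C)[C@@H](Br)CCC(C)=C2C1 | intermediate
33 | 21,24-epoxide of 32, oxygen anti to the C15 methyl and syn to O12 (4R,7S,9R,11R,15S,17S,21S,24R) | CC1(C)[C@H](Br)C[C@H](O[Si](CC)(CC)CC)[C@]1(C)[C@@]1(O)CC[C@]2(C)[C@@H](Br)CC[C@]3(C)O[C@]23C1 | intermediate
34 | neoirietetraol 7-O-triethylsilyl ether (4R,7S,9R,11R,15S,17S,21R,24R) | CC1(C)[C@H](Br)C[C@H](O[Si](CC)(CC)CC)[C@]1(C)[C@@]1(O)CC[C@]2(C)[C@@H](Br)CC[C@@](C)(O)[C@@]2(O)C1 | intermediate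
35 | neoirietetraol (4R,7S,9R,11R,15S,17S,21R,24R in SMILES atom numbering) | CC1(C)[C@H](Br)C[C@H](O)[C@]1(C)[C@@]1(O)CC[C@]2(C)[C@@H](Br)CC[C@@](C)(O)[C@@]2(O)C1 | target

## Step count and weakest steps

Total: 24 steps. Longest linear sequence: 17 steps (steps 1–12, then 20–24). The ring B branch (steps 13–19) contributes 7 steps before the union.

**Step 7 (key step).** The acid is α-branched and sits beside a quaternary carbon, so acyl transfer to the catalyst and enolisation may be slow. Intermolecular aldol reactions or enolisation of the aldehyde, or anhydride oligomerisation, could then take over. A mismatched catalyst would also erode the facial selectivity relative to C4.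
Fallback, from 12 back to 14: the acid is converted under neutral conditions (1-chloro-N,N,2-trimethylprop-1-en-1-amine, CH2Cl2) into the acid chloride F1. This is dehydrochlorinated with i-Pr2NEt to the methyl(alkyl)ketene F2. A Lewis acid such as ZnCl2 then promotes the intramolecular [2+2] cycloaddition of the ketene to the C7 aldehyde, which forms the same two bonds and can only give the cis-fused lactone 14. Face selectivity then rests on the C4 centre alone.

**Step 9.** The alkoxyphosphonium ion at the neopentylic C4 may eliminate to the cyclopentene or suffer a methyl shift from C2 instead of being displaced, and bromide may attack the lactone.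
Fallback, from 15 back to 16: the alcohol is converted at low temperature into the triflate F3 (Tf2O, pyridine), a discrete and far better leaving group. It is displaced with soluble Bu4NBr in toluene at 0 °C, where substitution can compete before ionisation sets in.

**Step 15.** Substitution at the neopentylic C17 may be slow and elimination to the cyclohexenone-type alkene may dominate.
Fallback, from 23 back to 24: the ketol is converted into the mesylate F4 (MsCl, Et3N). This is displaced with LiBr in refluxing butan-2-one, a separate substitution on an isolated sulfonate in which the neighbouring carbonyl still suppresses ionisation.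

**Step 20.** Both partners are hindered, so the ene reaction may be sluggish. A stepwise Prins pathway through the tertiary cation at C24 could lead to chloride capture or a shift from C15, and the Lewis acid could remove the silyl ether.
Fallback, from 18 and 29 back to 32 (the order of the two bonds to C11 is reversed and steps 12 and 20–22 are bypassed): iodine–lithium exchange on 29 (t-BuLi, Et2O/pentane, −78 °C) gives the alkyllithium F5. This adds to the Weinreb amide 18 to give the ketone F6, in which C11 is already bonded to C13. A Me2AlCl-promoted intramolecular carbonyl–ene reaction (the mode in which the tether is attached to the central alkene carbon) then closes ring A at C11–C26 and gives 32 directly. Its transition state places O12 axial, toward the C21 hydrogen that is transferred, but the configuration at C11 would have to be confirmed.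

**Step 22.** The doubly activated C26 methylene may protonate the alkylsamarium, leading to simple loss of iodine. Without a chelating group the facial selectivity at C11 rests only on the chair preference, and partial reduction of the bromides is possible.
Fallback, from 31 back to 34: the alkene of 31 is epoxidised first (mCPBA) to the epoxy ketone F7. This is hydrolysed with dilute HClO4 to the dihydroxy ketone F8, whose C24 alkoxide can chelate samarium together with the C11 ketone. The Barbier closure with SmI2 then delivers C13 so that O12 is syn to O25 and gives 34, which the acid of step 24 desilylates. This variant gives firmer control of C11 but a less certain face for the epoxidation on the monocyclic ring B.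

## Further compounds

F1 | step 7 | (4S)-4-[(tert-butyldimethylsilyl)oxy]-2,3,3-trimethyl-6-oxohexanoyl chloride (both C2 epimers) | CC(C)([C@@H](O[Si](C)(C)C(C)(C)C)CC=O)C(C)C(Cl)=O
F2 | step 7 | (5S)-5-[(tert-butyldimethylsilyl)oxy]-3,4,4-trimethyl-2-(oxomethylidene)heptan-7-al (methyl(alkyl)ketene of 12) | CC(=C=O)C(C)(C)[C@@H](O[Si](C)(C)C(C)(C)C)CC=O
F3 | step 9 | (1R,3S,5S)-1,2,2-trimethyl-7-oxo-6-oxabicyclo[3.2.0]heptan-3-yl trifluoromethanesulfonate | CC1(C)[C@@H](OS(=O)(=O)C(F)(F)F)C[C@@H]2OC(=O)[C@]12C
F4 | step 15 | (1R,2R)-2-methyl-3-oxo-2-(prop-2-en-1-yl)cyclohexyl methanesulfonate | O=C1CCC[C@@H](OS(C)(=O)=O)[C@@]1(C)CC=C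
F5 | step 20 | {2-[(1S,2S)-2-bromo-1,5-dimethyl-6-methylidenecyclohexyl]ethyl}lithium | [Li]CC[C@]1(C)[C@@H](Br)CCC(C)C1=C
F6 | step 20 | 1-[(1R,2S,4R)-4-bromo-1,5,5-trimethyl-2-(triethylsilyloxy)cyclopentyl]-3-[(1S,2S)-2-bromo-1,5-dimethyl-6-methylidenecyclohexyl]propan-1-one | CC1(C)[C@H](Br)C[C@H](O[Si](CC)(CC)CC)[C@]1(C)C(=O)CC[C@]1(C)[C@@H](Br)CCC(C)C1=C
F7 | step 22 | epoxy ketone: 31 with its C21=C24 double bond epoxidised anti to the C15 methyl group | CC1(C)[C@H](Br)C[C@H](O[Si](CC)(CC)CC)[C@]1(C)C(=O)C[C@@]12O[C@@]2(C)CC[C@H](Br)[C@@]1(C)CCI
F8 | step 22 | dihydroxy ketone: 31 with the trans C21/C24 diol of the target in place of the double bond | CC1(C)[C@H](Br)C[C@H](O[Si](CC)(CC)CC)[C@]1(C)C(=O)C[C@]1(O)[C@](C)(O)CC[C@H](Br)[C@@]1(C)CCI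
A1 | alternative 1 | iodo hydroxy ketone: C11 ketone on ring C (C4 benzyl ether, C7 silyl ether) linked through C26 to the C24 carbinol of a ring B diol carrying the 2-iodoethyl chain and the C17 benzyl ether | CC1(C)[C@@H](OCc2ccccc2)C[C@H](O[Si](C)(C)C(C)(C)C)[C@]1(C)C(=O)C[C@]1(O)[C@](C)(O)CC[C@@H](OCc2ccccc2)[C@@]1(C)CCI
A2 | alternative 1 | protected tetraol with all three rings (C4 and C17 as inverted benzyl ethers, C7 as tert-butyldimethylsilyl ether) | CC1(C)[C@@H](OCc2ccccc2)C[C@H](O[Si](C)(C)C(C)(C)C)[C@]1(C)[C@@]1(O)CC[C@]2(C)[C@H](OCc3ccccc3)CC[C@@](C)(O)[C@@]2(O)C1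
A3 | alternative 2 | 4-[(tert-butyldimethylsilyl)oxy]-3-{[(4-methoxybenzyl)oxy]methyl}-2-methylcyclopent-2-en-1-one | CC1=C(COCc2ccc(OC)cc2)[C@@H](O[Si](C)(C)C(C)(C)C)CC1=O
A4 | alternative 2 | 4-[(tert-butyldimethylsilyl)oxy]-3-{[(4-methoxybenzyl)oxy]methyl}-2,2,3-trimethylcyclopentan-1-one | CC1(C)C(=O)C[C@H](O[Si](C)(C)C(C)(C)C)[C@]1(C)COCc1ccc(OC)cc1
A5 | alternative 3 | 4-(benzyloxy)-2-[(tert-butyldimethylsilyl)oxy]-1,5,5-trimethyl-7-oxabicyclo[4.1.0]heptane (epoxide oxygen on the face of the silyloxy group) | C[C@@]12O[C@@H]1C(C)(C)[C@@H](OCc1ccccc1)C[C@@H]2O[Si](C)(C)C(C)(C)C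
A6 | alternative 3 | 4-(benzyloxy)-2-[(tert-butyldimethylsilyl)oxy]-1,5,5-trimethylcyclopentane-1-carbaldehyde | CC1(C)[C@@H](OCc2ccccc2)C[C@H](O[Si](C)(C)C(C)(C)C)[C@]1(C)C=O
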